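## Structural features

Hansfordiol B (14) is an achiral 5-alkylresorcinol: one benzene ring with hydroxyl groups on C1 and C3 and an unbranched seventeen-carbon chain on C5. In that chain C1' to C15' are methylene groups, C16' is a ketone carbonyl and C17' is the terminal methyl group. There is no stereocentre and no ring besides the arene, so no two stereocentres stand next to each other and nothing has to be controlled stereochemically. The fragile parts are the electron-rich resorcinol (acidic O–H, easily oxidised, open to electrophiles at C2, C4 and C6) and the methyl ketone (electrophilic, enolisable, reducible). The real difficulty is one of economy: a cheap aromatic building block and a cheap fatty-acid building block must be joined through fifteen unfunctionalised methylenes in few steps, with phenols and ketone masked against carbanions and then released together. The key step uses the fact that C4' is an ordinary CH2 between C3' and C5'. It can be brought in as C2 of 1,3-dithiane (8), which can be deprotonated and alkylated twice and then freed of sulfur, so bonds C3'–C4' and C4'–C5' form in one flask. In the dimethyl ether the ring C–H at C2, flanked by both methoxy groups, is itself open to lithiation, and this decides the order in which the two electrophiles are added.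

## Logic of the disconnections

14 ⇒ 13. The two aryl O–H bonds are traced back to O–CH3 bonds and the C16' carbonyl to the two C–O bonds of a dioxolane. The free phenols would quench any carbanion and the free ketone would be attacked by one, so both must be masked through the chain assembly. The gain is a neutral, base-stable intermediate. The demand is that one acidic operation removes both kinds of mask at the end without harming the ketone.

13 ⇒ 12. The two C–H bonds at C4' are replaced by two C–S bonds of a six-membered dithioketal. This turns an anonymous methylene into a carbon that was once a carbanion, which reveals where the chain can be cut. The demand on the forward step is a C–S hydrogenolysis that leaves the arene, the methyl ethers and the dioxolane alone; the dioxolane is kept to this point so that the ketone is not reduced.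

12 ⇒ 8 + 7 + 3 (through 9, 10 and 11). The bonds C3'–C4' and C4'–C5' are cut. The fifteen methylenes then divide as 3 (C1'–C3', from 3) + 1 (C4', from 8) + 11 (C5'–C15', from 7), and each outer piece maps onto a commercial acid. The gain is full convergence, with no ring and no stereocentre to worry about. The demand is two lithiations and two SN2 displacements in a fixed order in one flask: 7 is added first and 3 last, so that no alkyllithium ever meets the dimethoxyarene.

7 ⇒ 6 ⇒ 4 (through 5). The dioxolane C–O bonds are cut back to the ketone, and then the C16'–C17' bond is cut, which takes the methyl ketone back to a carboxylic acid derivative. This reaches a commercial ω-bromo acid with the right number of methylenes. The demand is a methyl transfer that stops at the ketone and does not touch the primary bromide.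

3 ⇒ 2 ⇒ 1. The C3'–Br bond is traced to a C3'–O bond and the alcohol to the carboxylic acid. This reaches a commercial arylpropanoic acid with the oxygen pattern already in place. The demand is only that reduction and bromination spare the methyl ethers.

## Other disconnections considered

Alternative 1: The arene is dismantled at ring bonds C4–C5 and C2–C3, leading to enone A1 and dimethyl malonate A2.
- Forward step: under methoxide, A2 would add to the β-carbon of A1, and the methyl-side ketone enolate would then condense onto one ester to close the carbocycle as the racemic trans keto ester A3. Saponification, decarboxylation and dehydrogenation would have to follow.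
- In favour: the reagents are cheap, no organolithium is needed, and the resorcinol would appear with free hydroxyls. On this last point it is better than the chosen plan, which must end with an ether cleavage.
- Against: A1 already contains the whole tether, so chain assembly is only moved into a less accessible precursor. Two stereocentres are made in A3 only to be erased. The dehydrogenation of a cyclohexane-1,3-dione to a resorcinol calls for halogenation–elimination or hot oxidants, and these endanger the α-positions of the distal ketone once its ketal is lost.
- Comparison: structurally it builds a ring that can be bought. Mechanistically the annulation is as dependable as a dithiane alkylation (equal on that point), but the aromatisation is the weak link. On step economy it is clearly longer.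

Alternative 2: The arene is cut at ring bonds C1–C2, C3–C4 and C1–C6, leading to cyclobutenone A4 and ethoxyacetylene A5.
- Forward step: on heating, A4 would open to a vinylketene, add A5 in a [2+2] sense, and reach the 3-ethoxyphenol A6 through two further electrocyclic steps and tautomerisation.
- In favour: the key step is neutral and thermal, needs no strong base or cold bath, leaves the ketal untouched and is regiospecific. On mildness of the key step it is better than the chosen plan.
- Against: A4 is not commercial and its preparation again presupposes the complete tether. A5 is volatile and costly. A6 still carries an alkyl aryl ether, so the final Lewis-acid dealkylation is not avoided (equal to the chosen plan on the end-game). The differentiated oxygens it delivers are of no use for a symmetric resorcinol.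
- Comparison: it is the more elegant mechanism, but it is structurally unnecessary here and several steps longer.

Alternative 3: Ring bond C5–C6 is cut, which unfolds the arene into the open-chain trioxo ester A7.
- Forward step: under mild base the C2 methylene of A7 would add to the C7 ketone, and dehydration and enolisation would give the resorcylate A8. Ester hydrolysis and decarboxylation would then be needed.
- In favour: it mirrors the polyketide logic by which such resorcinols arise in nature, the 1,3,5 pattern is automatic, and the phenols are never protected. On protecting-group economy at the arene it is better than the chosen plan.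
- Against: A7 is a sensitive polycarbonyl compound whose assembly requires acylating a polyanion with an activated long-chain acid that already holds the masked ketone. Its cyclisation can take other courses (Claisen closure onto the ester, or O-cyclisation to a pyrone). Two further operations follow A8.
- Comparison: mechanistically it is the most instructive, and it is equal to the chosen plan in having no stereochemical issue. It is less predictable in the ring-forming step and longer overall, and it again spends its effort on a ring that is commercially available.

Key step: step 5

Remark on the chemistry: the chain is numbered from C1' (bonded to ring carbon C5) to C17' (the methyl group). The sequence in which the two bromides enter the one-flask dialkylation is treated as a reaction condition, because the three components, the two bonds formed and the product are the same in either sequence.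

## Route

Step 1
Reactants: 1 3-(3,5-dimethoxyphenyl)propanoic acid
Product: 2 3-(3,5-dimethoxyphenyl)propan-1-ol
Conditions: LiAlH4, THF, 0 °C to rt; H2O, aq. NaOH work-up
Reagents that add atoms: none
Why: Hydride reduction of the carboxylic acid (through the aluminium carboxylate) to the primary alcohol; the arene and the aryl methyl ethers are inert to LiAlH4.

Step 2
Reactants: 2 3-(3,5-dimethoxyphenyl)propan-1-ol
Product: 3 1-(3-bromopropyl)-3,5-dimethoxybenzene
Conditions: CBr4, PPh3, CH2Cl2, 0 °C to rt
Reagents that add atoms: carbon tetrabromide, SMILES BrC(Br)(Br)Br
Why: Appel reaction: the alcohol is activated as an alkoxyphosphonium ion and displaced by bromide in an SN2 step at the primary carbon; the near-neutral conditions do not touch the methyl ethers or the electron-rich ring.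

Step 3
Reactants: 4 12-bromododecanoic acid
Product: 6 13-bromotridecan-2-one, via 12-bromododecanoyl chloride 5 (not isolated)
Conditions: (COCl)2, cat. DMF, CH2Cl2, 0 °C to rt; concentrate; then Me2CuLi (from MeLi and CuI), Et2O, −78 °C; MeOH, then aq. NH4Cl
Reagents that add atoms: lithium dimethylcuprate Me2CuLi (made in the flask from MeLi and CuI), SMILES [Li+].C[Cu-]C
Why: DMF-catalysed formation of the acid chloride followed by acylation of a Gilman cuprate; at −78 °C the acyl chloride reacts far faster than a primary alkyl bromide and the ketone formed is inert to the cuprate, so the reaction should stop at the ω-bromo methyl ketone.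

Step 4
Reactants: 6 13-bromotridecan-2-one
Product: 7 2-(11-bromoundecyl)-2-methyl-1,3-dioxolane
Conditions: ethylene glycol, cat. p-TsOH·H2O, toluene, reflux, Dean–Stark trap
Reagents that add atoms: ethane-1,2-diol, SMILES OCCO
Why: Acid-catalysed ketalisation driven by azeotropic removal of water; the primary bromide is stable to these conditions, and the dioxolane shields C16' from organolithium reagents and from Raney Ni later on.

Step 5
Reactants: 8 1,3-dithiane; 7 2-(11-bromoundecyl)-2-methyl-1,3-dioxolane; 3 1-(3-bromopropyl)-3,5-dimethoxybenzene
Product: 12 2-[3-(3,5-dimethoxyphenyl)propyl]-2-[11-(2-methyl-1,3-dioxolan-2-yl)undecyl]-1,3-dithiane, via 2-lithio-1,3-dithiane 9 (not isolated), via 2-[11-(2-methyl-1,3-dioxolan-2-yl)undecyl]-1,3-dithiane 10 (not isolated), via 2-lithio-2-[11-(2-methyl-1,3-dioxolan-2-yl)undecyl]-1,3-dithiane 11 (not isolated)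
Conditions: 8 (1.05 equiv), n-BuLi (1.05 equiv), THF, −30 °C; 7 (1.0 equiv), −78 °C to 0 °C; n-BuLi (1.0 equiv), −20 °C; 3 (1.1 equiv), DMPU, −78 °C to rt
Reagents that add atoms: none
Why: n-BuLi removes a C2 proton of 8 (acidified by the two sulfur atoms) to give 9, which displaces bromide from the primary carbon of 7 by SN2 and forms C4'–C5' in 10; a second charge of n-BuLi, added only after that alkylation is complete, turns 10 into the tertiary carbanion 11, which displaces bromide from 3 and forms C3'–C4' in 12. The closest known reaction type is the Corey–Seebach sequential dialkylation of 1,3-dithiane, in which the dithiane carbon serves as a methylene dianion equivalent. No ring is closed and no stereocentre is created: C2 of the dithiane in 12 carries two different chains but lies on the mirror plane of its ring, and it ends as the C4' methylene. The selectivity needed is hetero-dialkylation without homo-dialkylation, and the stepwise dosing of base secures it because 11 cannot exist before the second charge of n-BuLi; 8 is used in slight excess over 7 so that no 7 is left when base is added again. The order, 7 first and 3 last, is chosen so that n-BuLi never meets the dimethoxyarene, whose C–H between the two methoxy groups is prone to directed ortho-lithiation; 3 meets only the soft, hindered anion 11, which should react at the primary C–Br. Both bromides are primary and unbranched with no activated β-hydrogen, so substitution should prevail over elimination, and DMPU is added to speed the slower second alkylation. The ketone is inert as its dioxolane, which offers no proton acidic to n-BuLi at −20 °C.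

Step 6
Reactants: 12 2-[3-(3,5-dimethoxyphenyl)propyl]-2-[11-(2-methyl-1,3-dioxolan-2-yl)undecyl]-1,3-dithiane
Product: 13 2-[15-(3,5-dimethoxyphenyl)pentadecyl]-2-methyl-1,3-dioxolane
Conditions: Raney Ni (W-2, large excess), EtOH, reflux
Reagents that add atoms: none
Why: Mozingo desulfurisation: hydrogen adsorbed on the nickel cleaves both C–S bonds at C4' and replaces them by C–H; the benzene ring, the methyl ethers and the dioxolane are stable in refluxing ethanol, and the ketal keeps C16' from being reduced to an alcohol.

Step 7
Reactants: 13 2-[15-(3,5-dimethoxyphenyl)pentadecyl]-2-methyl-1,3-dioxolane
Product: 14 Hansfordiol B, 17-(3,5-dihydroxyphenyl)heptadecan-2-one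
Conditions: BBr3 (6 equiv), CH2Cl2, −78 °C to rt; then 1 M aq. HCl, THF, rt
Reagents that add atoms: water, SMILES O
Why: Lewis-acid cleavage of aryl methyl ethers: boron binds each ether oxygen and bromide attacks the methyl group, giving aryl borates that hydrolyse on work-up; the same reagent opens the dioxolane and the acidic aqueous work-up completes its hydrolysis to the C16' ketone. Excess BBr3 is used because the ketal oxygens also bind boron.

## Compound list

1 | 3-(3,5-dimethoxyphenyl)propanoic acid | COc1cc(CCC(=O)O)cc(OC)c1 | starting material
2 | 3-(3,5-dimethoxyphenyl)propan-1-ol | COc1cc(CCCO)cc(OC)c1 | intermediate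
3 | 1-(3-bromopropyl)-3,5-dimethoxybenzene | COc1cc(CCCBr)cc(OC)c1 | intermediate
4 | 12-bromododecanoic acid | OC(=O)CCCCCCCCCCCBr | starting material
5 | 12-bromododecanoyl chloride | ClC(=O)CCCCCCCCCCCBr | intermediate
6 | 13-bromotridecan-2-one | CC(=O)CCCCCCCCCCCBr | intermediate
7 | 2-(11-bromoundecyl)-2-methyl-1,3-dioxolane | CC1(CCCCCCCCCCCBr)OCCO1 | intermediate
8 | 1,3-dithiane | C1CSCSC1 | starting material
9 | 2-lithio-1,3-dithiane | [Li]C1SCCCS1 | intermediate
10 | 2-[11-(2-methyl-1,3-dioxolan-2-yl)undecyl]-1,3-dithiane | CC1(CCCCCCCCCCCC2SCCCS2)OCCO1 | intermediate
11 | 2-lithio-2-[11-(2-methyl-1,3-dioxolan-2-yl)undecyl]-1,3-dithiane | CC1(CCCCCCCCCCCC2([Li])SCCCS2)OCCO1 | intermediate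
12 | 2-[3-(3,5-dimethoxyphenyl)propyl]-2-[11-(2-methyl-1,3-dioxolan-2-yl)undecyl]-1,3-dithiane | COc1cc(CCCC2(CCCCCCCCCCCC3(C)OCCO3)SCCCS2)cc(OC)c1 | intermediate
13 | 2-[15-(3,5-dimethoxyphenyl)pentadecyl]-2-methyl-1,3-dioxolane | COc1cc(CCCCCCCCCCCCCCCC2(C)OCCO2)cc(OC)c1 | intermediate
14 | Hansfordiol B, 17-(3,5-dihydroxyphenyl)heptadecan-2-one | CC(=O)CCCCCCCCCCCCCCCc1cc(O)cc(O)c1 | target

## Step count and risk

Total: 7 steps (step 3 runs acid chloride formation and cuprate acylation without isolating 5). Longest linear sequence: 5 steps (4 → 6 → 7 → 12 → 13 → 14; the branch from 1 is equally long).

Step 5 (key step). The most likely failure is incomplete metalation of 10, whose remaining C2–H is less acidic and more hindered than that of 8. Unconsumed n-BuLi would then still be present when 3 is added and could attack 3 by bromine–lithium exchange or ring lithiation. The displacement by the hindered anion 11 could also be slow enough to let elimination compete. The fallback changes the linchpin to a carbon acid that needs no alkyllithium. It sets out from 7 and 3. Bis(phenylsulfonyl)methane is alkylated with 7 (NaH, DMF) to give 2-[12,12-bis(phenylsulfonyl)dodecyl]-2-methyl-1,3-dioxolane F1. F1 is alkylated again with 3 (NaH, DMF, cat. NaI, 60–80 °C) to give 2-[15-(3,5-dimethoxyphenyl)-12,12-bis(phenylsulfonyl)pentadecyl]-2-methyl-1,3-dioxolane F2. Both sulfonyl groups are then removed reductively with Mg in MeOH. The fallback comes back to the route at 13, so step 6 is not needed.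

Step 7. The most likely failure is stalling of the ether cleavage at the monomethyl ether stage, because the ketal oxygens and the liberated carbonyl compete for the Lewis acid. Slow condensation of the freed methyl ketone under prolonged exposure to the boron halide is a second risk. The fallback separates the two unmaskings and replaces the Lewis acid by a protic cleavage. It sets out from 13. The dioxolane alone is hydrolysed with aqueous HCl in THF to give 17-(3,5-dimethoxyphenyl)heptadecan-2-one F3. The methyl ethers are then cleaved with 48% aqueous HBr in AcOH at reflux. The fallback comes back at 14.

Step 6. The most likely failure is incomplete C–S hydrogenolysis with a batch of low activity, or loss of the lipophilic product by adsorption on the large excess of metal; a very active batch could begin to hydrogenate the arene. The fallback removes sulfur by hydrolysis and oxygen by reduction. It sets out from 12. The dithiane is unmasked with MeI and CaCO3 in aqueous MeCN (buffered, so the dioxolane stays) to give 1-(3,5-dimethoxyphenyl)-15-(2-methyl-1,3-dioxolan-2-yl)pentadecan-4-one F4. The C4' carbonyl is then removed by Wolff–Kishner reduction in the Huang-Minlon manner (N2H4·H2O, KOH, diethylene glycol, 130 to 200 °C), to which the ketal is stable. The fallback comes back at 13. Any partial O-demethylation by hot KOH would be harmless, since step 7 removes both methyl groups anyway.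

Step 3. The most likely failure is loss of chemoselectivity if the temperature rises: the cuprate would then couple at the primary bromide or the acid chloride would be hydrolysed back to 4 during transfer. The fallback replaces the cuprate by a Weinreb ketone synthesis. It sets out from 4. Coupling with MeNHOMe·HCl (EDC·HCl, i-Pr2NEt, CH2Cl2) gives 12-bromo-N-methoxy-N-methyldodecanamide F5. MeMgBr in THF at 0 °C then gives the ketone through a chelated tetrahedral intermediate that cannot add a second time; a Grignard reagent without copper does not displace a primary bromide at this temperature. The fallback comes back at 6.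

## Further compounds

F1 | step 5 | 2-[12,12-bis(phenylsulfonyl)dodecyl]-2-methyl-1,3-dioxolane | CC1(CCCCCCCCCCCC(S(=O)(=O)c2ccccc2)S(=O)(=O)c3ccccc3)OCCO1
F2 | step 5 | 2-[15-(3,5-dimethoxyphenyl)-12,12-bis(phenylsulfonyl)pentadecyl]-2-methyl-1,3-dioxolane | COc1cc(CCCC(CCCCCCCCCCCC2(C)OCCO2)(S(=O)(=O)c3ccccc3)S(=O)(=O)c4ccccc4)cc(OC)c1
F3 | step 7 | 17-(3,5-dimethoxyphenyl)heptadecan-2-one | CC(=O)CCCCCCCCCCCCCCCc1cc(OC)cc(OC)c1
F4 | step 6 | 1-(3,5-dimethoxyphenyl)-15-(2-methyl-1,3-dioxolan-2-yl)pentadecan-4-one | COc1cc(CCCC(=O)CCCCCCCCCCCC2(C)OCCO2)cc(OC)c1
F5 | step 3 | 12-bromo-N-methoxy-N-methyldodecanamide | CON(C)C(=O)CCCCCCCCCCCBr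
A1 | alternative 1 | (E)-19-(2-methyl-1,3-dioxolan-2-yl)nonadec-3-en-2-one | CC(=O)/C=C/CCCCCCCCCCCCCCCC1(C)OCCO1
A2 | alternative 1 | dimethyl malonate | COC(=O)CC(=O)OC
A3 | alternative 1 | methyl trans-2-[15-(2-methyl-1,3-dioxolan-2-yl)pentadecyl]-4,6-dioxocyclohexane-1-carboxylate (racemic) | COC(=O)[C@@H]1[C@@H](CCCCCCCCCCCCCCCC2(C)OCCO2)CC(=O)CC1=O
A4 | alternative 2 | 3-[15-(2-methyl-1,3-dioxolan-2-yl)pentadecyl]cyclobut-2-en-1-one | O=C1C=C(CCCCCCCCCCCCCCCC2(C)OCCO2)C1
A5 | alternative 2 | ethoxyacetylene | CCOC#C
A6 | alternative 2 | 3-ethoxy-5-[15-(2-methyl-1,3-dioxolan-2-yl)pentadecyl]phenol | CCOc1cc(O)cc(CCCCCCCCCCCCCCCC2(C)OCCO2)c1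
A7 | alternative 3 | methyl 22-(2-methyl-1,3-dioxolan-2-yl)-3,5,7-trioxodocosanoate | COC(=O)CC(=O)CC(=O)CC(=O)CCCCCCCCCCCCCCCC1(C)OCCO1
A8 | alternative 3 | methyl 2,4-dihydroxy-6-[15-(2-methyl-1,3-dioxolan-2-yl)pentadecyl]benzoate | COC(=O)c1c(O)cc(O)cc1CCCCCCCCCCCCCCCC2(C)OCCO2
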